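**Plan**
- Retrosynthetic cuts, in order: the two MOM ethers on O5 and O2'; the C3–O bond (back to a C3–H flavone); ring C at C4a–C4, C4–C3 and O1–C2; last the C4a–iodine bond and the terminal alkyne carbon.
- Enabling feature: in ring C, carbonyl carbon C4 is bonded only to C4a, C3 and its own oxygen, and O1 sits on C8a next to C4a. C4 can therefore be carbon monoxide, ring A a 2-iodophenol, and C2–C3 with ring B an arylacetylene.
- Forward: ring A, bought as 3-hydroxy-4,5-dimethoxybenzaldehyde, becomes the fully substituted iodophenol in five steps, with iodine placed at C4a by carbamate-directed lithiation. Ring B, bought as 2-hydroxy-4-methoxybenzaldehyde, becomes the alkyne in two steps.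
- Ring C is the only ring built. It forms in one pot from iodophenol, CO and alkyne; C3 is then hydroxylated by lithiation, borylation and oxidation, and both MOM ethers are removed.
- Stereochemistry: the target has no stereocentre and no configurable double bond, so nothing has to be set.

Key step: step 8

Remark on numbering: flavone locants (O1, C2 to C8a, C1' to C6') are also used for the corresponding atoms of all precursors.

Remark on protecting groups: O5 and O2' are carried as methoxymethyl (MOM) ethers. Unlike benzyl ethers they offer no benzylic C–H to s-BuLi, the one on O5 reinforces the carbamate in the lithiation, and one acid treatment removes both.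

**Step 1**
Reactants: 1 3-hydroxy-4,5-dimethoxybenzaldehyde
Product: 2 5-formyl-2,3-dimethoxyphenyl N,N-diethylcarbamate
Conditions: Et2NCOCl, K2CO3, MeCN, reflux
Reagents that add atoms: N,N-diethylcarbamoyl chloride, CCN(CC)C(=O)Cl
Why: O-carbamoylation of a phenoxide (nucleophilic acyl substitution) is routine, the non-enolizable aldehyde is inert to K2CO3, and the group installed is the strongest oxygen-based director for the later ortho-lithiation.

**Step 2**
Reactants: 2 5-formyl-2,3-dimethoxyphenyl N,N-diethylcarbamate
Product: 4 5-hydroxy-2,3-dimethoxyphenyl N,N-diethylcarbamate, via aryl formate 3 (not isolated)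
Conditions: mCPBA, CH2Cl2, 0 °C to rt; aq NaHCO3 wash; crude formate, K2CO3 (cat), MeOH, 0 °C
Reagents that add atoms: 3-chloroperoxybenzoic acid (mCPBA), O=C(OO)c1cccc(Cl)c1
Why: In this Baeyer–Villiger oxidation the methoxy group para to the formyl carbon makes aryl migration in the Criegee adduct faster than hydride migration, so formate 3 should form, and catalytic carbonate in methanol transesterifies the formate without touching the far less electrophilic carbamate.

**Step 3**
Reactants: 4 5-hydroxy-2,3-dimethoxyphenyl N,N-diethylcarbamate
Product: 5 2,3-dimethoxy-5-(methoxymethoxy)phenyl N,N-diethylcarbamate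
Conditions: NaH, DMF, 0 °C; MOMCl, 0 °C to rt
Reagents that add atoms: chloromethyl methyl ether (MOMCl), COCCl
Why: Williamson-type O-alkylation of the sodium phenoxide with a very reactive chloromethyl ether is reliable, and the carbamate and methyl ethers are inert to NaH at this temperature.

**Step 4**
Reactants: 5 2,3-dimethoxy-5-(methoxymethoxy)phenyl N,N-diethylcarbamate
Product: 7 2-iodo-5,6-dimethoxy-3-(methoxymethoxy)phenyl N,N-diethylcarbamate, via aryllithium 6 (not isolated)
Conditions: s-BuLi, TMEDA, THF, −78 °C; I2 in THF, −78 °C to rt; aq Na2S2O3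
Reagents that add atoms: iodine, [I][I]
Why: In this directed ortho-metalation the only free position ortho to the carbamate (C4a) lies between the carbamate and the MOM ether, whose combined complexation and acidification should steer s-BuLi/TMEDA there rather than to C6 (flanked by the weaker MOM/OMe pair), and at −78 °C aryllithium 6 is iodinated before an anionic ortho-Fries shift can begin.

**Step 5**
Reactants: 7 2-iodo-5,6-dimethoxy-3-(methoxymethoxy)phenyl N,N-diethylcarbamate
Product: 8 2-iodo-5,6-dimethoxy-3-(methoxymethoxy)phenol
Conditions: NaOH (excess), EtOH/H2O, reflux; aq NH4Cl to about pH 7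
Reagents that add atoms: none
Why: Alkaline hydrolysis (addition–elimination at the carbamoyl carbon) of an aryl N,N-diethylcarbamate needs forcing base, which the electron-rich aryl iodide (no SNAr pathway), the acetal and the methyl ethers tolerate, and the near-neutral work-up keeps the MOM ether.

**Step 6**
Reactants: 9 2-hydroxy-4-methoxybenzaldehyde
Product: 10 4-methoxy-2-(methoxymethoxy)benzaldehyde
Conditions: NaH, DMF, 0 °C; MOMCl, 0 °C to rt
Reagents that add atoms: chloromethyl methyl ether (MOMCl), COCCl
Why: Full deprotonation with NaH breaks the hydrogen bond to the aldehyde, and the free phenoxide is O-alkylated by MOMCl (Williamson-type etherification) while the non-enolizable aldehyde stays untouched.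

**Step 7**
Reactants: 10 4-methoxy-2-(methoxymethoxy)benzaldehyde
Product: 11 1-ethynyl-4-methoxy-2-(methoxymethoxy)benzene
Conditions: dimethyl (1-diazo-2-oxopropyl)phosphonate, K2CO3, MeOH, rt
Reagents that add atoms: dimethyl (1-diazo-2-oxopropyl)phosphonate, CC(=O)C(=[N+]=[N-])P(=O)(OC)OC
Why: In the Ohira–Bestmann form of the Seyferth–Gilbert homologation, methanolysis frees the diazomethylphosphonate anion, which olefinates the aldehyde, and loss of N2 with a 1,2-hydrogen shift gives the terminal alkyne under conditions mild enough for the MOM ether.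

**Step 8**
Reactants: 8 2-iodo-5,6-dimethoxy-3-(methoxymethoxy)phenol; 11 1-ethynyl-4-methoxy-2-(methoxymethoxy)benzene; 12 carbon monoxide
Product: 15 7,8,4'-trimethoxy-5,2'-bis(methoxymethoxy)flavone, via hydroxyaryl ynone 13 (not isolated), via diethylamino enone 14 (not isolated)
Conditions: PdCl2(dppf) (5 mol %; dppf = 1,1'-bis(diphenylphosphino)ferrocene), CO (20 bar), Et2NH, 120 °C, autoclave, no copper salt
Reagents that add atoms: none
Why: PdCl2(dppf) is reduced in the amine/CO medium to zerovalent palladium, which inserts into the C4a–iodine bond of 8; CO then inserts to give an aroylpalladium iodide, the amine-deprotonated alkyne 11 takes the place of iodide, and reductive elimination forges C4a–C4 and C4–C3 in ynone 13. Conjugate addition of Et2NH turns 13 into enaminone 14, and the C8a hydroxyl then attacks C2 and expels the amine, so ring C closes at O1–C2 by an addition–elimination that is formally a 6-endo-dig oxa-Michael cyclization. The closest known reaction type is the palladium-catalysed carbonylative annulation of 2-iodophenols with terminal arylacetylenes in a secondary amine, that is, a carbonylative Sonogashira coupling with cyclization in the same pot. No stereocentre arises, so the step has only chemo- and regioselectivity to meet. Carbonylative coupling must beat direct alkynylation (which would end in a benzofuran) and aminocarbonylation: 20 bar of CO, the absence of copper salts and the rapid CO insertion of an electron-rich, doubly ortho-substituted arylpalladium favour the first, while the two ortho oxygens shield the acyl carbon from Et2NH. Flavone must beat aurone and O8a must beat O5: the enaminone pathway together with the donor 2,4-dioxygenated ring B makes C2 the electrophilic carbon (6-endo, not 5-exo at C3), and O5 is blocked as its MOM ether so that only the C8a oxygen can close the ring.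

**Step 9**
Reactants: 15 7,8,4'-trimethoxy-5,2'-bis(methoxymethoxy)flavone
Product: 18 3-hydroxy-7,8,4'-trimethoxy-5,2'-bis(methoxymethoxy)flavone, via 3-lithioflavone 16 (not isolated), via flavon-3-ylboronate 17 (not isolated)
Conditions: LiN(iPr)2, THF, −78 °C; B(OMe)3, −78 to 0 °C; AcOH, 30% H2O2, 0 °C to rt
Reagents that add atoms: hydrogen peroxide, OO
Why: Deprotonation of flavones at C3 by a lithium amide followed by borylation and peroxide oxidation is a known route to flavonols, since C3–H is the most acidic site (vinylic, next to the lithium-binding C4 carbonyl, with extra chelation from the 2'-OMOM oxygen), the aryl C–H bonds are beyond the reach of LiN(iPr)2, and the C–B bond is oxidized by 1,2-migration under weakly acidic conditions that spare the flavonol.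

**Step 10**
Reactants: 18 3-hydroxy-7,8,4'-trimethoxy-5,2'-bis(methoxymethoxy)flavone
Product: 19 3,5,2'-trihydroxy-7,8,4'-trimethoxyflavone
Conditions: HCl (cat), MeOH, 50 °C
Reagents that add atoms: none
Why: Acid-catalysed acetal exchange with methanol removes both MOM ethers (the one on O5 especially fast, because the freed phenol hydrogen-bonds to the C4 carbonyl), while the aryl methyl ethers and the flavonol core are stable to dilute HCl.

**Compound list**
1 | 3-hydroxy-4,5-dimethoxybenzaldehyde | COc1cc(C=O)cc(O)c1OC | starting material
2 | 5-formyl-2,3-dimethoxyphenyl N,N-diethylcarbamate | CCN(CC)C(=O)Oc1cc(C=O)cc(OC)c1OC | intermediate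
3 | 5-(formyloxy)-2,3-dimethoxyphenyl N,N-diethylcarbamate | CCN(CC)C(=O)Oc1cc(OC=O)cc(OC)c1OC | intermediate
4 | 5-hydroxy-2,3-dimethoxyphenyl N,N-diethylcarbamate | CCN(CC)C(=O)Oc1cc(O)cc(OC)c1OC | intermediate
5 | 2,3-dimethoxy-5-(methoxymethoxy)phenyl N,N-diethylcarbamate | CCN(CC)C(=O)Oc1cc(OCOC)cc(OC)c1OC | intermediate
6 | 2-lithio-5,6-dimethoxy-3-(methoxymethoxy)phenyl N,N-diethylcarbamate | CCN(CC)C(=O)Oc1c([Li])c(OCOC)cc(OC)c1OC | intermediate
7 | 2-iodo-5,6-dimethoxy-3-(methoxymethoxy)phenyl N,N-diethylcarbamate | CCN(CC)C(=O)Oc1c(I)c(OCOC)cc(OC)c1OC | intermediate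
8 | 2-iodo-5,6-dimethoxy-3-(methoxymethoxy)phenol | COCOc1cc(OC)c(OC)c(O)c1I | intermediate
9 | 2-hydroxy-4-methoxybenzaldehyde | COc1ccc(C=O)c(O)c1 | starting material
10 | 4-methoxy-2-(methoxymethoxy)benzaldehyde | COCOc1cc(OC)ccc1C=O | intermediate
11 | 1-ethynyl-4-methoxy-2-(methoxymethoxy)benzene | C#Cc1ccc(OC)cc1OCOC | intermediate
12 | carbon monoxide | [C-]#[O+] | starting material
13 | 1-[2-hydroxy-3,4-dimethoxy-6-(methoxymethoxy)phenyl]-3-[4-methoxy-2-(methoxymethoxy)phenyl]prop-2-yn-1-one | COCOc1cc(OC)ccc1C#CC(=O)c1c(O)c(OC)c(OC)cc1OCOC | intermediate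
14 | (E)-3-(diethylamino)-1-[2-hydroxy-3,4-dimethoxy-6-(methoxymethoxy)phenyl]-3-[4-methoxy-2-(methoxymethoxy)phenyl]prop-2-en-1-one | CCN(CC)/C(=C/C(=O)c1c(O)c(OC)c(OC)cc1OCOC)c1ccc(OC)cc1OCOC | intermediate
15 | 7,8,4'-trimethoxy-5,2'-bis(methoxymethoxy)flavone | COCOc1cc(OC)ccc1-c1cc(=O)c2c(OCOC)cc(OC)c(OC)c2o1 | intermediate
16 | 3-lithio-7,8,4'-trimethoxy-5,2'-bis(methoxymethoxy)flavone | COCOc1cc(OC)ccc1-c1oc2c(OC)c(OC)cc(OCOC)c2c(=O)c1[Li] | intermediate
17 | dimethyl [7,8,4'-trimethoxy-5,2'-bis(methoxymethoxy)flavon-3-yl]boronate | COCOc1cc(OC)ccc1-c1oc2c(OC)c(OC)cc(OCOC)c2c(=O)c1B(OC)OC | intermediate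
18 | 3-hydroxy-7,8,4'-trimethoxy-5,2'-bis(methoxymethoxy)flavone | COCOc1cc(OC)ccc1-c1oc2c(OC)c(OC)cc(OCOC)c2c(=O)c1O | intermediate
19 | 3,5,2'-trihydroxy-7,8,4'-trimethoxyflavone | COc1ccc(-c2oc3c(OC)c(OC)cc(O)c3c(=O)c2O)c(O)c1 | target

Total step count: 10
Longest linear sequence: 8 steps (steps 1 to 5, then 8, 9 and 10)

**Steps most likely to fail**

**Step 8.**
- Oxidative addition at a carbon–iodine bond flanked by two oxygens may be sluggish.
- The hindered aroylpalladium may lose CO, so that direct alkynylation and benzofuran closure take over.
- Diethylamine may intercept the aroylpalladium.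

The fallback sets out from 8 and 11 and returns at 13, and through it at 15. C4 is brought in as a formyl carbon instead of CO, and the three bonds are made one after another.
- Alkyne 11 is deprotonated with n-BuLi in THF at −78 °C and formylated with DMF (quench into aq KH2PO4) to give 3-[4-methoxy-2-(methoxymethoxy)phenyl]prop-2-ynal F1.
- Iodophenol 8 is deprotonated with MeMgCl in the presence of LiCl and subjected to iodine–magnesium exchange with iPrMgCl·LiCl at −20 °C.
- The arylmagnesium phenoxide is added to F1 to give racemic 2-{1-hydroxy-3-[4-methoxy-2-(methoxymethoxy)phenyl]prop-2-yn-1-yl}-5,6-dimethoxy-3-(methoxymethoxy)phenol F2.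
- MnO2 in CH2Cl2 should oxidize F2 to ynone 13, now isolated. Warming 13 with Et2NH in EtOH should close ring C by way of 14 to give 15.

**Step 9.**
- The C3 anion may open ring C by expelling the C8a phenoxide if the temperature rises.
- Deprotonation may stay incomplete.
- The boronate may be protodeboronated before it is oxidized.

The fallback sets out from 15 and returns at 18. The oxygen is delivered electrophilically instead of through a carbanion.
- Dimethyldioxirane in acetone/CH2Cl2 at 0 °C should epoxidize the C2–C3 enol-ether double bond. This gives racemic, cis-fused 2,3-epoxy-7,8,4'-trimethoxy-5,2'-bis(methoxymethoxy)flavanone F3.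
- A trace of p-TsOH in CH2Cl2 should open the oxirane at C2, where the cation is stabilized by O1 and ring B, and loss of the C3 proton gives 18.
- Partial loss of a MOM group at this point is harmless, because step 10 follows.

**Step 5.**
- Hydrolysis may stall at a carbamate hemmed in by iodine and methoxy.
- Iodine may be lost slowly during long exposure to hot alkali.

The fallback sets out from 7 and returns at 8. Cleavage changes from hydroxide attack to hydride delivery.
- Cp2Zr(H)Cl, generated in the flask from Cp2ZrCl2 and LiAlH(OtBu)3 in THF at rt, should reduce the carbamoyl C=O.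
- The resulting hemiaminal zirconate collapses to the zirconium phenoxide, which gives 8 on aqueous work-up.
- Aryl halides, acetals and methyl ethers are tolerated by this reagent.
- This fallback makes no new compound (entry F0).

**Further compounds**
F1 | step 8 | 3-[4-methoxy-2-(methoxymethoxy)phenyl]prop-2-ynal | O=CC#Cc1ccc(OC)cc1OCOC
F2 | step 8 | racemic 2-{1-hydroxy-3-[4-methoxy-2-(methoxymethoxy)phenyl]prop-2-yn-1-yl}-5,6-dimethoxy-3-(methoxymethoxy)phenol | COCOc1cc(OC)ccc1C#CC(O)c1c(O)c(OC)c(OC)cc1OCOC
F3 | step 9 | 2,3-epoxy-7,8,4'-trimethoxy-5,2'-bis(methoxymethoxy)flavanone (racemic, cis-fused oxirane, one enantiomer drawn) | O=C1[C@H]2O[C@@]2(c2ccc(OC)cc2OCOC)Oc2c(OC)c(OC)cc(OCOC)c21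
F0 | step 5 | none | none
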